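**Retrosynthetic overview**
1. Target 21 ⇒ triol 19 + palmitic acid 20: the ester C–O bond is made last on the only aliphatic hydroxyl, after both MOM groups of 18 are removed.
2. Ring A (C1 carries CH2O, C2 the ether oxygen to ring B, C3 OH, C5 OMe) ⇒ cyclobutenone 9 + methoxyacetylene 13. The strategy rests on the C3 hydroxyl lying meta to the C5 methoxyl, the pattern a ketene carbonyl and an ynol ether leave, while the C2 aryloxy group rides on the sp3 carbon of the four-membered ring. C3–C4 and C5–C6 are formed and C2–C3 is re-formed in the ring closure.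
3. 9 ⇒ 3-ethoxycyclobutenone 7 (1,2-addition of LiCH2OMOM, carbonyl transposition) ⇒ aryloxyketene 6 + ethoxyacetylene 4 by [2+2] cycloaddition.
4. The inter-ring ether comes from O-alkylation of orcinol mono-MOM ether 2 with chloroacetic acid, so no aryl–oxygen coupling is needed.
5. Ring order: ring B is bought as orcinol 1; ring A is the only ring built, in step 6, around the finished ether.

Key step: step 6

Remark on the chemistry: the target has no stereocentre, so 7, 8, 9, 15 and 17 are carried as racemates (8 as a diastereomer mixture) and their sp3 centres vanish on aromatisation; MOM = methoxymethyl; MOMCl, chloroacetic acid and tributyl[(methoxymethoxy)methyl]stannane are taken as purchased reagents.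

**Step 1**
Reactants: 1 orcinol (5-methylbenzene-1,3-diol)
Product: 2 3-(methoxymethoxy)-5-methylphenol
Conditions: MOMCl (1.0 equiv), iPr2NEt, THF/CH2Cl2, 0 °C to rt
Reagents that add atoms: chloromethyl methyl ether (MOMCl), COCCl
Why: O-alkylation of the symmetric resorcinol with one equivalent of MOMCl (Williamson-type, statistical) should give the mono-ether, separable by chromatography from unchanged orcinol and the bis-ether.

**Step 2**
Reactants: 2 3-(methoxymethoxy)-5-methylphenol
Product: 3 2-[3-(methoxymethoxy)-5-methylphenoxy]acetic acid
Conditions: ClCH2CO2H, NaOH, H2O, 90 °C; then cold 1 M HCl to pH 3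
Reagents that add atoms: chloroacetic acid, OC(=O)CCl
Why: Williamson ether synthesis of the phenoxide with chloroacetate is the classical aryloxyacetic acid preparation, and the MOM acetal tolerates hot base and brief cold acidification.

**Step 3**
Reactants: 3 2-[3-(methoxymethoxy)-5-methylphenoxy]acetic acid; 4 ethoxyacetylene
Product: 7 3-ethoxy-4-[3-(methoxymethoxy)-5-methylphenoxy]cyclobut-2-en-1-one (racemic), via acid chloride 5 (not isolated), via aryloxyketene 6 (not isolated)
Conditions: 1-chloro-N,N,2-trimethylprop-1-en-1-amine, CH2Cl2, 0 °C to rt; then added slowly to 4 (3 equiv), Et3N, CH2Cl2, 40 °C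
Reagents that add atoms: none
Why: The neutral chloroenamine forms the acid chloride without free HCl (the MOM ether survives), Et3N dehydrochlorinates it to the aryloxyketene, and the thermal ketene–ynol ether [2+2] cycloaddition joins the ketene carbonyl carbon to the unsubstituted alkyne carbon, which fixes the 3-ethoxy-4-aryloxy arrangement.

**Step 4**
Reactants: 7 3-ethoxy-4-[3-(methoxymethoxy)-5-methylphenoxy]cyclobut-2-en-1-one
Product: 9 3-[(methoxymethoxy)methyl]-4-[3-(methoxymethoxy)-5-methylphenoxy]cyclobut-2-en-1-one (racemic), via cyclobutenol 8 (not isolated)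
Conditions: Bu3SnCH2OCH2OCH3, n-BuLi, THF, −78 °C; then 7, −78 °C; then 1 M HCl, THF/H2O, 0 °C
Reagents that add atoms: tributyl[(methoxymethoxy)methyl]stannane, CCCC[Sn](CCCC)(CCCC)COCOC; water, O
Why: Tin–lithium exchange gives the alkoxymethyllithium, which adds 1,2 to the vinylogous ester carbonyl (enolisation at C4 would give an antiaromatic cyclobutadienolate and should not compete), and mild acid hydrolysis of the β-ethoxy allylic carbinol transposes the carbonyl (Stork–Danheiser transposition, the usual entry to 3-substituted cyclobutenones).

**Step 5**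
Reactants: 10 chloroacetaldehyde dimethyl acetal (2-chloro-1,1-dimethoxyethane)
Product: 13 methoxyacetylene, via chloro enol ether 11 (not isolated), via sodium methoxyethynide 12 (not isolated)
Conditions: NaNH2 (3 equiv), liquid NH3, −33 °C; then cold saturated aqueous NaCl; distilled into toluene at −78 °C
Reagents that add atoms: none
Why: Successive base-induced loss of methanol and of HCl (double β-elimination, the standard alkoxyacetylene preparation) gives the sodium acetylide, which water protonates, and the volatile alkyne is collected directly in the solvent of the next step.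

**Step 6**
Reactants: 9 3-[(methoxymethoxy)methyl]-4-[3-(methoxymethoxy)-5-methylphenoxy]cyclobut-2-en-1-one; 13 methoxyacetylene
Product: 18 2-[3-(methoxymethoxy)-5-methylphenoxy]-5-methoxy-3-[(methoxymethoxy)methyl]phenol, via vinylketene 14 (not isolated), via vinylcyclobutenone 15 (not isolated), via dienylketene 16 (not isolated), via cyclohexadienone 17 (not isolated)
Conditions: 13 (5 equiv), toluene, sealed tube, 90 °C
Reagents that add atoms: none
Why: Heating opens 9 by conrotatory 4π electrocyclic ring opening to vinylketene 14, methoxyacetylene adds across the ketene C=C in a [2+2] cycloaddition (its CH carbon to the ketene carbonyl carbon) to give 15, which opens again to dienylketene 16, and 6π disrotatory electrocyclisation to dienone 17 followed by tautomerisation gives the phenol. The closest known reaction is the Danheiser benzannulation of 4-substituted cyclobutenones with alkoxyalkynes; an aryloxy group on C4 is uncommon but occupies the sp3 carbon that alkyl groups occupy in the known cases. Ring A, the only ring formed, is closed by the 6π electrocyclisation that rejoins C2 to C3 after the intermolecular step has made C3–C4 and C5–C6. No stereocentre is created that survives, since the sp3 centres of 9, 15 and 17 are lost on aromatisation. The step needs regioselectivity, which the polarity of the ynol ether secures by sending its nucleophilic unsubstituted carbon to the electrophilic ketene carbon, so that the methoxyl ends meta to the new hydroxyl. It also needs outward rotation of the aryloxy group in the first ring opening, which its donor character favours and which leaves hydrogen on the inside of the triene terminus for closure, while excess alkyne limits ketene dimerisation and O-acylation of the product.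

**Step 7**
Reactants: 18 2-[3-(methoxymethoxy)-5-methylphenoxy]-5-methoxy-3-[(methoxymethoxy)methyl]phenol
Product: 19 3-(hydroxymethyl)-2-(3-hydroxy-5-methylphenoxy)-5-methoxyphenol
Conditions: HCl (2 M in MeOH), 0 °C to rt
Reagents that add atoms: none
Why: Acid-catalysed transacetalisation with methanol cleaves the aryl and the alkyl MOM ether alike, methanol traps the methoxymethyl cation away from the electron-rich rings, and the methyl ether and diaryl ether are inert.

**Step 8**
Reactants: 19 3-(hydroxymethyl)-2-(3-hydroxy-5-methylphenoxy)-5-methoxyphenol; 20 palmitic acid (hexadecanoic acid)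
Product: 21 Betaethrin H, [3-hydroxy-2-(3-hydroxy-5-methylphenoxy)-5-methoxyphenyl]methyl hexadecanoate
Conditions: 20 (1.2 equiv), PPh3, DIAD, THF, 0 °C to rt
Reagents that add atoms: none
Why: Mitsunobu esterification activates only the aliphatic hydroxyl as an alkoxyphosphonium ion and uses the carboxylic acid, far more acidic than the phenols, as pronucleophile, so the primary benzylic alcohol should be esterified with both phenols left free.

**Compound list**
1 | orcinol (5-methylbenzene-1,3-diol) | Cc1cc(O)cc(O)c1 | starting material
2 | 3-(methoxymethoxy)-5-methylphenol | COCOc1cc(C)cc(O)c1 | intermediate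
3 | 2-[3-(methoxymethoxy)-5-methylphenoxy]acetic acid | OC(=O)COc1cc(C)cc(OCOC)c1 | intermediate
4 | ethoxyacetylene | CCOC#C | starting material
5 | 2-[3-(methoxymethoxy)-5-methylphenoxy]acetyl chloride (not isolated) | O=C(Cl)COc1cc(C)cc(OCOC)c1 | intermediate
6 | [3-(methoxymethoxy)-5-methylphenoxy]ketene (not isolated) | O=C=COc1cc(C)cc(OCOC)c1 | intermediate
7 | 3-ethoxy-4-[3-(methoxymethoxy)-5-methylphenoxy]cyclobut-2-en-1-one (racemic) | CCOC1=CC(=O)C1Oc1cc(C)cc(OCOC)c1 | intermediate
8 | 3-ethoxy-1-[(methoxymethoxy)methyl]-4-[3-(methoxymethoxy)-5-methylphenoxy]cyclobut-2-en-1-ol (formed as its lithium alkoxide; diastereomer mixture; not isolated) | CCOC1=CC(O)(COCOC)C1Oc1cc(C)cc(OCOC)c1 | intermediate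
9 | 3-[(methoxymethoxy)methyl]-4-[3-(methoxymethoxy)-5-methylphenoxy]cyclobut-2-en-1-one (racemic) | O=C1C=C(COCOC)C1Oc1cc(C)cc(OCOC)c1 | intermediate
10 | chloroacetaldehyde dimethyl acetal (2-chloro-1,1-dimethoxyethane) | COC(CCl)OC | starting material
11 | 2-chloro-1-methoxyethene (E/Z mixture; not isolated) | COC=CCl | intermediate
12 | sodium methoxyethynide (not isolated) | COC#[C-].[Na+] | intermediate
13 | methoxyacetylene | COC#C | intermediate
14 | (3Z)-4-[3-(methoxymethoxy)-5-methylphenoxy]-3-[(methoxymethoxy)methyl]buta-1,3-dien-1-one (vinylketene; aryloxy group trans to the ketene carbon; not isolated) | O=C=C/C(COCOC)=C/Oc1cc(C)cc(OCOC)c1 | intermediate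
15 | 3-methoxy-4-{(Z)-2-[3-(methoxymethoxy)-5-methylphenoxy]-1-[(methoxymethoxy)methyl]ethenyl}cyclobut-2-en-1-one (racemic; not isolated) | O=C1C=C(OC)C1/C(COCOC)=C/Oc1cc(C)cc(OCOC)c1 | intermediate
16 | (3E,5Z)-3-methoxy-6-[3-(methoxymethoxy)-5-methylphenoxy]-5-[(methoxymethoxy)methyl]hexa-1,3,5-trien-1-one (dienylketene; not isolated) | O=C=C/C(OC)=C\C(COCOC)=C\Oc1cc(C)cc(OCOC)c1 | intermediate
17 | 3-methoxy-6-[3-(methoxymethoxy)-5-methylphenoxy]-5-[(methoxymethoxy)methyl]cyclohexa-2,4-dien-1-one (racemic; not isolated) | O=C1C=C(OC)C=C(COCOC)C1Oc1cc(C)cc(OCOC)c1 | intermediate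
18 | 2-[3-(methoxymethoxy)-5-methylphenoxy]-5-methoxy-3-[(methoxymethoxy)methyl]phenol | COCOCc1cc(OC)cc(O)c1Oc1cc(C)cc(OCOC)c1 | intermediate
19 | 3-(hydroxymethyl)-2-(3-hydroxy-5-methylphenoxy)-5-methoxyphenol | OCc1cc(OC)cc(O)c1Oc1cc(C)cc(O)c1 | intermediate
20 | palmitic acid (hexadecanoic acid) | CCCCCCCCCCCCCCCC(=O)O | starting material
21 | Betaethrin H, [3-hydroxy-2-(3-hydroxy-5-methylphenoxy)-5-methoxyphenyl]methyl hexadecanoate | CCCCCCCCCCCCCCCC(=O)OCc1cc(OC)cc(O)c1Oc1cc(C)cc(O)c1 | target

**Step count**
Total: 8 steps. Longest linear sequence: 7 steps (steps 1, 2, 3, 4, 6, 7, 8); step 5 is a one-step side branch.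

**Steps most likely to fail**

1. Step 6. The volatile ynol ether may oligomerise or leave the hot solution before it traps the vinylketene, so the ketene would be lost to dimerisation and to O-acylation of the product phenol; the donor-substituted triene terminus may also slow the final closure. Fallback, setting out from 9 and 13 and returning at 19: methoxyacetylene 13 would be lithiated (n-BuLi, THF, −78 °C) and silylated with Me3SiCl to give (methoxyethynyl)trimethylsilane F1, a distillable ynol ether that can be weighed, stays in solution and resists oligomerisation. Heated with 9 (toluene, 110 °C), it should enter the same cascade under the same polarity control, the silicon-bearing carbon bonding to the ketene carbon, and give 2-[3-(methoxymethoxy)-5-methylphenoxy]-5-methoxy-3-[(methoxymethoxy)methyl]-6-(trimethylsilyl)phenol F2. The silyl group then sits between the hydroxyl and the methoxyl, the most electron-rich carbon of ring A, so HCl in MeOH (as in step 7) should remove it by ipso-protodesilylation together with both MOM groups and deliver triol 19.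

2. Step 3. The aryloxyketene may dimerise or oligomerise under triethylamine faster than ethoxyacetylene captures it. Fallback, setting out from 3 and returning at 9: acid 3 would be treated with 1,1'-carbonyldiimidazole and then dimethylamine to give N,N-dimethyl-2-[3-(methoxymethoxy)-5-methylphenoxy]acetamide F3. Tf2O and 2,4,6-collidine (CH2Cl2, −20 °C to rt) in the presence of 3-(methoxymethoxy)prop-1-yne (C#CCOCOC) would convert it into N,N-dimethyl-2-[3-(methoxymethoxy)-5-methylphenoxy]ethenylideneammonium triflate F4, a keteniminium salt that does not dimerise and adds stepwise to unactivated terminal alkynes (terminal alkyne carbon to the central carbon, internal carbon to the aryloxy-bearing carbon). The resulting N,N-dimethyl-{3-[(methoxymethoxy)methyl]-4-[3-(methoxymethoxy)-5-methylphenoxy]cyclobut-2-en-1-ylidene}ammonium triflate F5 would be hydrolysed with aqueous NaHCO3 to cyclobutenone 9, so that compound 7 and step 4 are bypassed.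

3. Step 8. A phenolic oxygen may be acylated or alkylated, or a phenol may attack the activated benzylic carbon and give oligomeric benzyl aryl ethers. Fallback, setting out from 19 and returning at 21: exhaustive acylation with palmitoyl chloride (3.3 equiv, pyridine, CH2Cl2) would give [3-(hexadecanoyloxy)-2-[3-(hexadecanoyloxy)-5-methylphenoxy]-5-methoxyphenyl]methyl hexadecanoate F6. Its two aryl esters are far better acyl donors than the benzylic alkyl ester and would be cleaved selectively by aminolysis with pyrrolidine (2.2 equiv, THF, 0 °C), leaving target 21.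

**Further compounds**
F1 | step 6 | (methoxyethynyl)trimethylsilane | COC#C[Si](C)(C)C
F2 | step 6 | 2-[3-(methoxymethoxy)-5-methylphenoxy]-5-methoxy-3-[(methoxymethoxy)methyl]-6-(trimethylsilyl)phenol | COCOCc1cc(OC)c([Si](C)(C)C)c(O)c1Oc1cc(C)cc(OCOC)c1
F3 | step 3 | N,N-dimethyl-2-[3-(methoxymethoxy)-5-methylphenoxy]acetamide | CN(C)C(=O)COc1cc(C)cc(OCOC)c1
F4 | step 3 | N,N-dimethyl-2-[3-(methoxymethoxy)-5-methylphenoxy]ethenylideneammonium triflate | C[N+](C)=C=COc1cc(C)cc(OCOC)c1.[O-]S(=O)(=O)C(F)(F)F
F5 | step 3 | N,N-dimethyl-{3-[(methoxymethoxy)methyl]-4-[3-(methoxymethoxy)-5-methylphenoxy]cyclobut-2-en-1-ylidene}ammonium triflate (racemic) | C[N+](C)=C1C=C(COCOC)C1Oc1cc(C)cc(OCOC)c1.[O-]S(=O)(=O)C(F)(F)F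
F6 | step 8 | [3-(hexadecanoyloxy)-2-[3-(hexadecanoyloxy)-5-methylphenoxy]-5-methoxyphenyl]methyl hexadecanoate | CCCCCCCCCCCCCCCC(=O)OCc1cc(OC)cc(OC(=O)CCCCCCCCCCCCCCC)c1Oc1cc(C)cc(OC(=O)CCCCCCCCCCCCCCC)c1
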